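**Retrosynthetic overview**

- The chain is cut at C9–C10 into methyl 9-oxononanoate and a C10–C18 terminal alkynyl oxirane. One union makes the C9–C10 bond, creates the E-C10=C11 olefin by syn-hydrometalation and sets C9 (S) under ligand control, on the intact, unprotected oxirane.
- C10–C11 therefore come from acetylene, used twice as a two-carbon linchpin between two aldehydes: as an acetylide towards C12, then as an alkenylzinc towards C9.
- The only ring, the oxirane O–C12–C13, is closed before the union from an anti-chlorohydrin: C13–Cl by organocatalytic α-chlorination, C12–O by Cornforth-controlled acetylide addition, closure with inversion at C13 (trans, 12S,13S).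
- The Z-C15=C16 enyne comes from a Wittig reaction of a C12–C15 ester ylide with a silylated propynal; C18–Br is introduced last.

Key step: step 6

Assumption: the senses of induction of the two chiral catalysts are assigned from their accepted models ((2S,5S)-2,5-diphenylpyrrolidine gives the (R)-2-chloroaldehyde by steric shielding; (+)-MIB directs addition to the Re face of an aliphatic aldehyde, the mirror image of (−)-MIB); should either run opposite, the enantiomeric catalyst is used and nothing else changes.

**Step 1**
Reactants: 1 (4-ethoxy-4-oxobutyl)triphenylphosphonium bromide; 2 3-(triisopropylsilyl)prop-2-ynal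
Product: 4 ethyl (4Z)-7-(triisopropylsilyl)hept-4-en-6-ynoate, via ylide 3 (not isolated)
Conditions: NaHMDS (1.0 equiv), THF, −78 °C, 30 min; then 2, −78 → 0 °C
Reagents that add atoms: none
Why: Wittig olefination of a non-stabilised ylide under lithium-free conditions proceeds through the kinetically preferred cis-oxaphosphetane, so the C15=C16 bond should form with Z geometry, and the bulky silyl group keeps the ynal from conjugate addition.

**Step 2**
Reactants: 4 ethyl (4Z)-7-(triisopropylsilyl)hept-4-en-6-ynoate
Product: 5 (4Z)-7-(triisopropylsilyl)hept-4-en-6-ynal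
Conditions: DIBAL-H (1.1 equiv), CH2Cl2, −78 °C; MeOH, then aq. Rochelle salt
Reagents that add atoms: none
Why: Partial reduction of an ester with DIBAL-H at −78 °C stops at the aluminium hemiacetal, which should release the aldehyde only on work-up, and neither the Z-enyne nor the C–Si bond reacts with the hydride at this temperature.

**Step 3**
Reactants: 5 (4Z)-7-(triisopropylsilyl)hept-4-en-6-ynal
Product: 6 (2R,4Z)-2-chloro-7-(triisopropylsilyl)hept-4-en-6-ynal
Conditions: NCS (1.2 equiv), (2S,5S)-2,5-diphenylpyrrolidine (10 mol%), CH2Cl2, 0 °C → rt; pentane, filtration, cold concentration; crude 6 used at once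
Reagents that add atoms: N-chlorosuccinimide, O=C1CCC(=O)N1Cl
Why: Enamine-catalysed asymmetric α-chlorination, in which the C2-symmetric pyrrolidine forms an E-enamine with one face shielded by the adjacent phenyl group, so NCS should deliver chlorine to the open face and set C13 as the (R)-chloride, the product being a poorer enamine donor than the starting aldehyde.

**Step 4**
Reactants: 6 (2R,4Z)-2-chloro-7-(triisopropylsilyl)hept-4-en-6-ynal; 7 ethynyltrimethylsilane
Product: 9 (3S,4R,6Z)-4-chloro-1-(trimethylsilyl)-9-(triisopropylsilyl)non-6-ene-1,8-diyn-3-ol, via lithium acetylide 8 (not isolated)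
Conditions: 7 (1.5 equiv), n-BuLi (1.4 equiv), THF, −78 °C, 30 min; then 6, −78 °C, 1 h; H2O quench
Reagents that add atoms: none
Why: 1,2-Addition of a lithium acetylide to an α-chloroaldehyde under Cornforth (dipole-minimised) control, in which the nucleophile should attack anti to the C14 chain in the conformer with C=O and C–Cl antiparallel, giving the 1,2-anti chlorohydrin with C12 as S, while the weakly basic acetylide at −78 °C should spare the labile C13 centre.

**Step 5**
Reactants: 9 (3S,4R,6Z)-4-chloro-1-(trimethylsilyl)-9-(triisopropylsilyl)non-6-ene-1,8-diyn-3-ol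
Product: 11 (2S,3S)-2-ethynyl-3-[(2Z)-5-(triisopropylsilyl)pent-2-en-4-yn-1-yl]oxirane, via silylated oxirane 10 (not isolated)
Conditions: KOH (3 equiv), EtOH, 0 °C → rt
Reagents that add atoms: none
Why: Williamson-type 3-exo-tet ring closure in which the C12 alkoxide displaces the C13 chloride with inversion, so the anti chlorohydrin should give the trans (12S,13S) oxirane, while ethoxide removes the alkynyl SiMe3 group and leaves the hindered Si(i-Pr)3 group in place.

**Step 6**
Reactants: 11 (2S,3S)-2-ethynyl-3-[(2Z)-5-(triisopropylsilyl)pent-2-en-4-yn-1-yl]oxirane; 12 methyl 9-oxononanoate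
Product: 15 methyl (9S,10E,12S,13S,15Z)-12,13-epoxy-9-hydroxy-18-(triisopropylsilyl)octadeca-10,15-dien-17-ynoate, via alkenylborane 13 (not isolated), via alkenylzinc 14 (not isolated)
Conditions: Cy2BH (1.05 equiv), toluene, 0 °C → rt, 1 h; Me2Zn (1.1 equiv), −78 °C; (+)-MIB (5 mol%); 12 (slow addition), −20 → 0 °C; H2O quench
Reagents that add atoms: none
Why: Syn-hydroboration of the terminal alkyne of 11 gives (E)-alkenylborane 13, boron-to-zinc exchange with Me2Zn gives alkenyl(methyl)zinc 14, and 14 adds to aldehyde 12 through the amino-alkoxide-bridged dizinc transition state formed with (+)-MIB. The closest known reaction type is the catalytic asymmetric addition of alkenylzinc reagents, made by hydroboration and transmetalation, to aldehydes under amino-alcohol catalysis, which is established for unbranched aliphatic aldehydes and for alkynes carrying propargylic oxygen functions. No ring is closed; the oxirane made in step 5 is carried through unchanged. The new stereocentre C9 is controlled by the ligand alone (Re-face delivery, 9S), since C12 and C13 lie four atoms away across a rigid E-olefin, and the E geometry of C10=C11 follows from syn-hydroboration and retentive transmetalation. The step needs chemoselective hydroboration of the terminal alkyne (secured by one equivalent of the bulky borane and by the Si(i-Pr)3 group shielding the other alkyne), attack on the aldehyde and not the ester (secured by the low reactivity of organozinc reagents) and alkenyl transfer in preference to methyl transfer. The zinc alkoxide formed cannot open the oxirane intramolecularly, because a 2,5-dihydrofuran would require a Z-C10=C11 bond.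

**Step 7**
Reactants: 15 methyl (9S,10E,12S,13S,15Z)-12,13-epoxy-9-hydroxy-18-(triisopropylsilyl)octadeca-10,15-dien-17-ynoate
Product: 16 methyl (9S,10E,12S,13S,15Z)-12,13-epoxy-9-hydroxyoctadeca-10,15-dien-17-ynoate
Conditions: TBAF (1.1 equiv, 1 M in THF), THF, 0 °C, 30 min
Reagents that add atoms: none
Why: Fluoride-induced protodesilylation of an alkynylsilane, driven by the strong Si–F bond, should free the C18–H alkyne at 0 °C without touching the oxirane, the allylic alcohol or the methyl ester.

**Step 8**
Reactants: 16 methyl (9S,10E,12S,13S,15Z)-12,13-epoxy-9-hydroxyoctadeca-10,15-dien-17-ynoate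
Product: 17 methyl (9S,10E,12S,13S,15Z)-18-bromo-12,13-epoxy-9-hydroxyoctadeca-10,15-dien-17-ynoate
Conditions: NBS (1.1 equiv), AgNO3 (10 mol%), acetone, rt, dark
Reagents that add atoms: N-bromosuccinimide, O=C1CCC(=O)N1Br
Why: Silver-catalysed electrophilic bromination of a terminal alkyne proceeds through a silver acetylide that takes Br+ from NBS, so only the C18–H bond should react, under near-neutral conditions that the alkenyl oxirane and the allylic alcohol should tolerate.

**Compound list**

1 | (4-ethoxy-4-oxobutyl)triphenylphosphonium bromide | CCOC(=O)CCC[P+](c1ccccc1)(c1ccccc1)c1ccccc1.[Br-] | starting material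
2 | 3-(triisopropylsilyl)prop-2-ynal | O=CC#C[Si](C(C)C)(C(C)C)C(C)C | starting material
3 | ethyl 4-(triphenyl-λ5-phosphanylidene)butanoate (ylide) | CCOC(=O)CCC=P(c1ccccc1)(c1ccccc1)c1ccccc1 | intermediate
4 | ethyl (4Z)-7-(triisopropylsilyl)hept-4-en-6-ynoate | CCOC(=O)CC/C=C\C#C[Si](C(C)C)(C(C)C)C(C)C | intermediate
5 | (4Z)-7-(triisopropylsilyl)hept-4-en-6-ynal | O=CCC/C=C\C#C[Si](C(C)C)(C(C)C)C(C)C | intermediate
6 | (2R,4Z)-2-chloro-7-(triisopropylsilyl)hept-4-en-6-ynal | O=C[C@H](Cl)C/C=C\C#C[Si](C(C)C)(C(C)C)C(C)C | intermediate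
7 | ethynyltrimethylsilane | C#C[Si](C)(C)C | starting material
8 | lithium (trimethylsilyl)acetylide | [Li]C#C[Si](C)(C)C | intermediate
9 | (3S,4R,6Z)-4-chloro-1-(trimethylsilyl)-9-(triisopropylsilyl)non-6-ene-1,8-diyn-3-ol | C[Si](C)(C)C#C[C@H](O)[C@H](Cl)C/C=C\C#C[Si](C(C)C)(C(C)C)C(C)C | intermediate
10 | trimethyl{[(2S,3S)-3-[(2Z)-5-(triisopropylsilyl)pent-2-en-4-yn-1-yl]oxiran-2-yl]ethynyl}silane | C[Si](C)(C)C#C[C@@H]1O[C@H]1C/C=C\C#C[Si](C(C)C)(C(C)C)C(C)C | intermediate
11 | (2S,3S)-2-ethynyl-3-[(2Z)-5-(triisopropylsilyl)pent-2-en-4-yn-1-yl]oxirane | C#C[C@@H]1O[C@H]1C/C=C\C#C[Si](C(C)C)(C(C)C)C(C)C | intermediate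
12 | methyl 9-oxononanoate | COC(=O)CCCCCCCC=O | starting material
13 | dicyclohexyl{(E)-2-[(2S,3S)-3-[(2Z)-5-(triisopropylsilyl)pent-2-en-4-yn-1-yl]oxiran-2-yl]ethenyl}borane | B(C1CCCCC1)(C2CCCCC2)/C=C/[C@@H]3O[C@H]3C/C=C\C#C[Si](C(C)C)(C(C)C)C(C)C | intermediate
14 | methyl{(E)-2-[(2S,3S)-3-[(2Z)-5-(triisopropylsilyl)pent-2-en-4-yn-1-yl]oxiran-2-yl]ethenyl}zinc | C[Zn]/C=C/[C@@H]1O[C@H]1C/C=C\C#C[Si](C(C)C)(C(C)C)C(C)C | intermediate
15 | methyl (9S,10E,12S,13S,15Z)-12,13-epoxy-9-hydroxy-18-(triisopropylsilyl)octadeca-10,15-dien-17-ynoate | COC(=O)CCCCCCC[C@H](O)/C=C/[C@@H]1O[C@H]1C/C=C\C#C[Si](C(C)C)(C(C)C)C(C)C | intermediate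
16 | methyl (9S,10E,12S,13S,15Z)-12,13-epoxy-9-hydroxyoctadeca-10,15-dien-17-ynoate | COC(=O)CCCCCCC[C@H](O)/C=C/[C@@H]1O[C@H]1C/C=C\C#C | intermediate
17 | methyl (9S,10E,12S,13S,15Z)-18-bromo-12,13-epoxy-9-hydroxyoctadeca-10,15-dien-17-ynoate | COC(=O)CCCCCCC[C@H](O)/C=C/[C@@H]1O[C@H]1C/C=C\C#CBr | target

**Step count and risks**

Total step count: 8. Longest linear sequence: 8 (from 1 and 2; compounds 7 and 12 are purchased).

The three steps most likely to fail:

Step 6 (key step). The alkenyl group may be transferred to the unbranched aldehyde with too little facial discrimination, or the ligand-accelerated pathway may not outrun the background addition, so that C9 forms as a mixture. The fallback sets C9 by ketone reduction in place of C–C addition and sets out from 11 and 12. The same hydroboration and transmetalation, run with an achiral promoter (2-(dimethylamino)ethanol), should give methyl (9RS,10E,12S,13S,15Z)-12,13-epoxy-9-hydroxy-18-(triisopropylsilyl)octadeca-10,15-dien-17-ynoate F1 as a C9 epimer mixture. Dess–Martin oxidation (NaHCO3, CH2Cl2, 0 °C) should give the γ,δ-epoxy enone, methyl (10E,12S,13S,15Z)-12,13-epoxy-9-oxo-18-(triisopropylsilyl)octadeca-10,15-dien-17-ynoate F2. Corey–Bakshi–Shibata reduction ((R)-Me-CBS, catecholborane, toluene, −78 °C), with the alkenyl group as the large substituent, should then return the (9S)-alcohol, and the route is rejoined at 15.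

Step 4. The Cornforth bias may be incomplete, so that the syn chlorohydrin, and from it the cis oxirane, contaminates the product. The fallback replaces substrate-controlled addition by reagent-controlled reduction at C12 and sets out from 9 as obtained, in mixture with its C3 epimer. Dess–Martin oxidation should give the α-chloro ynone, (4R,6Z)-4-chloro-1-(trimethylsilyl)-9-(triisopropylsilyl)non-6-ene-1,8-diyn-3-one F3. Noyori asymmetric transfer hydrogenation (RuCl[(R,R)-TsDPEN](p-cymene), i-PrOH, rt, base-free) should reduce it under catalyst control to the (3S)-carbinol, and the route is rejoined at 9.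

Step 3. Enantiopurity at C13 may be lost by enamine- or enol-mediated racemisation of the α-chloroaldehyde during the reaction or its isolation. The fallback uses resolution in place of asymmetric catalysis and sets out from 5. Chlorination with NCS and DL-proline should give racemic (4Z)-2-chloro-7-(triisopropylsilyl)hept-4-en-6-ynal F4. Lithium acetylide (acetylene, n-BuLi, THF, −78 °C) should give the racemic anti chlorohydrin, rac-(3S*,4R*,6Z)-4-chloro-9-(triisopropylsilyl)non-6-ene-1,8-diyn-3-ol F5. Lipase-mediated kinetic resolution (Burkholderia cepacia lipase, vinyl acetate, MTBE, rt) should, by the Kazlauskas rule with ethynyl as the medium group, acylate the unwanted enantiomer to (3R,4S,6Z)-4-chloro-9-(triisopropylsilyl)non-6-ene-1,8-diyn-3-yl acetate F6 and leave (3S,4R,6Z)-4-chloro-9-(triisopropylsilyl)non-6-ene-1,8-diyn-3-ol F7. Treatment of F7 with KOH in EtOH closes the oxirane, and the route is rejoined at 11.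

**Further compounds**

F1 | step 6 | methyl (9RS,10E,12S,13S,15Z)-12,13-epoxy-9-hydroxy-18-(triisopropylsilyl)octadeca-10,15-dien-17-ynoate (C9 epimer mixture) | COC(=O)CCCCCCCC(O)/C=C/[C@@H]1O[C@H]1C/C=C\C#C[Si](C(C)C)(C(C)C)C(C)C
F2 | step 6 | methyl (10E,12S,13S,15Z)-12,13-epoxy-9-oxo-18-(triisopropylsilyl)octadeca-10,15-dien-17-ynoate | COC(=O)CCCCCCCC(=O)/C=C/[C@@H]1O[C@H]1C/C=C\C#C[Si](C(C)C)(C(C)C)C(C)C
F3 | step 4 | (4R,6Z)-4-chloro-1-(trimethylsilyl)-9-(triisopropylsilyl)non-6-ene-1,8-diyn-3-one | C[Si](C)(C)C#CC(=O)[C@H](Cl)C/C=C\C#C[Si](C(C)C)(C(C)C)C(C)C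
F4 | step 3 | rac-(4Z)-2-chloro-7-(triisopropylsilyl)hept-4-en-6-ynal (racemate; C2 left undefined in the SMILES) | O=CC(Cl)C/C=C\C#C[Si](C(C)C)(C(C)C)C(C)C
F5 | step 3 | rac-(3S*,4R*,6Z)-4-chloro-9-(triisopropylsilyl)non-6-ene-1,8-diyn-3-ol (anti racemate; C3 and C4 left undefined in the SMILES) | C#CC(O)C(Cl)C/C=C\C#C[Si](C(C)C)(C(C)C)C(C)C
F6 | step 3 | (3R,4S,6Z)-4-chloro-9-(triisopropylsilyl)non-6-ene-1,8-diyn-3-yl acetate | C#C[C@@H](OC(C)=O)[C@@H](Cl)C/C=C\C#C[Si](C(C)C)(C(C)C)C(C)C
F7 | step 3 | (3S,4R,6Z)-4-chloro-9-(triisopropylsilyl)non-6-ene-1,8-diyn-3-ol | C#C[C@H](O)[C@H](Cl)C/C=C\C#C[Si](C(C)C)(C(C)C)C(C)C
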